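**Plan**
- Retrosynthesis: after removal of twelve benzyl ethers, the benzotropolone is cut at C6–C7 and C8–C9 (benzo[7]annulene numbering, with the C9–O bridge restored). This gives a 2-ethynylchroman gallate and a flavanyl-substituted ortho-formyl aryl diazomethyl ketone.
- Enabling feature: C5(=O), C6(OH), C9 and the fused benzo ring are the atoms of a 2-benzopyrylium-4-olate, a cyclic carbonyl ylide. C7–C8 is a terminal alkyne that already carries the C7 flavanyl group.
- Each cis-flavan-3-ol is cut at O1–C2 and C4–C4a, back to 3,5-bis(benzyloxy)phenol and an erythro epoxy alcohol. One epoxy alcohol comes from acrolein and a silylacetylene, the other from a formylphthalide built from 2,3-dihydroxybenzoic acid.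
- Forward order: the pyran ring of each half is made first (Mitsunobu ether, then epoxide–arene closure) and galloylated. The phthalide is unfolded to the formyl diazo ketone, the seven-membered ring is closed last, and global hydrogenolysis follows.
- Stereochemistry: all four centres come from two Sharpless kinetic resolutions with L-(+)-diisopropyl tartrate. Mitsunobu inversion turns the erythro epoxy alcohols into the 2,3-cis (2R,3R) series, and the key step leaves no new stereocentre.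

Key step: step 21

Remark: the given structure carries the second flavanyl group at C7, next to the tropolone hydroxyl, and the route is built for exactly this connectivity. The hydroxy ketone of step 14 is drawn open-chain although it equilibrates with its five-membered hemiketal.

**Route**

Step 1
Reactants: 1 (triisopropylsilyl)acetylene; 2 acrolein
Product: 3 rac-5-(triisopropylsilyl)pent-1-en-4-yn-3-ol
Conditions: n-BuLi, THF, −78 °C; then 2, −78 → 0 °C; aq. NH4Cl
Reagents that add atoms: none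
Why: Lithium acetylide addition to an enal is a fast 1,2-addition at low temperature, and the bulky silyl cap keeps the small enynol non-volatile and shields the alkyne terminus in the next steps.

Step 2
Reactants: 3 rac-5-(triisopropylsilyl)pent-1-en-4-yn-3-ol
Product: 4 (S)-1-[(R)-oxiran-2-yl]-3-(triisopropylsilyl)prop-2-yn-1-ol
Conditions: Ti(OiPr)4 (0.2 equiv), L-(+)-diisopropyl tartrate (0.24 equiv), t-BuOOH (0.55 equiv), 4 Å MS, CH2Cl2, −20 °C
Reagents that add atoms: tert-butyl hydroperoxide, CC(C)(C)OO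
Why: Sharpless kinetic resolution of a secondary allylic alcohol: with the L-(+)-tartrate the (R)-alcohol should be epoxidised much faster and anti to the carbinol substituent, giving the erythro (S,R) epoxy alcohol and setting both stereocentres of this half, while the (S)-alcohol remains and is separated by chromatography.

Step 3
Reactants: 4 (S)-1-[(R)-oxiran-2-yl]-3-(triisopropylsilyl)prop-2-yn-1-ol; 5 3,5-bis(benzyloxy)phenol
Product: 6 (R)-2-{(R)-1-[3,5-bis(benzyloxy)phenoxy]-3-(triisopropylsilyl)prop-2-yn-1-yl}oxirane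
Conditions: PPh3, DIAD, toluene, 0 °C → rt
Reagents that add atoms: none
Why: Mitsunobu etherification of a propargylic carbinol by a phenol proceeds by SN2 with inversion (S → R), which converts the erythro epoxy alcohol into the threo aryl ether that maps onto the 2,3-cis chroman; the silyl cap disfavours allenyl (SN2') attack and the epoxide is inert.

Step 4
Reactants: 6 (R)-2-{(R)-1-[3,5-bis(benzyloxy)phenoxy]-3-(triisopropylsilyl)prop-2-yn-1-yl}oxirane
Product: 7 (2R,3R)-5,7-bis(benzyloxy)-2-[(triisopropylsilyl)ethynyl]chroman-3-ol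
Conditions: BF3·OEt2 (0.3 equiv), CH2Cl2, −78 → −40 °C
Reagents that add atoms: none
Why: Intramolecular Friedel–Crafts epoxide–arene alkylation: the very electron-rich ring attacks the primary epoxide carbon in a 6-endo closure that forms C4–C4a without touching either stereocentre, so the (2R,3R) cis chromanol should result; a plain Lewis acid is chosen over a carbophilic gold catalyst because of the aryl propargyl ether.

Step 5
Reactants: 7 (2R,3R)-5,7-bis(benzyloxy)-2-[(triisopropylsilyl)ethynyl]chroman-3-ol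
Product: 8 (2R,3R)-5,7-bis(benzyloxy)-2-ethynylchroman-3-ol
Conditions: Bu4NF, THF, 0 °C
Reagents that add atoms: none
Why: Fluoride-induced protodesilylation of a silylalkyne is selective and is done before esterification so that no ester is exposed to basic fluoride.

Step 6
Reactants: 8 (2R,3R)-5,7-bis(benzyloxy)-2-ethynylchroman-3-ol; 9 3,4,5-tris(benzyloxy)benzoic acid
Product: 10 (2R,3R)-5,7-bis(benzyloxy)-2-ethynylchroman-3-yl 3,4,5-tris(benzyloxy)benzoate
Conditions: EDC·HCl, DMAP, CH2Cl2, rt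
Reagents that add atoms: none
Why: Steglich esterification acylates the hindered axial 3-hydroxyl through the acylpyridinium ion with retention at C3, and the terminal alkyne is inert.

Step 7
Reactants: 11 2,3-dihydroxybenzoic acid
Product: 12 5-bromo-2,3-dihydroxybenzoic acid
Conditions: Br2 (1.05 equiv), AcOH, rt
Reagents that add atoms: bromine, BrBr
Why: Electrophilic aromatic bromination goes to C5, the position para to the 2-hydroxyl and meta to the carboxyl group, where both directors agree.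

Step 8
Reactants: 12 5-bromo-2,3-dihydroxybenzoic acid
Product: 13 benzyl 2,3-bis(benzyloxy)-5-bromobenzoate
Conditions: BnBr (3.3 equiv), K2CO3, DMF, 60 °C
Reagents that add atoms: benzyl bromide, BrCc1ccccc1
Why: Williamson O-alkylation of both phenoxides and the carboxylate protects the catechol for the final hydrogenolysis and makes an ester that can direct metalation.

Step 9
Reactants: 13 benzyl 2,3-bis(benzyloxy)-5-bromobenzoate
Product: 16 6,7-bis(benzyloxy)-4-bromoisobenzofuran-1(3H)-one, via formyl ester 14 (not isolated), via hydroxymethyl ester 15 (not isolated)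
Conditions: TMPMgCl·LiCl (1.3 equiv), THF, −20 °C; DMF, −20 °C → rt; then MeOH, NaBH4, 0 °C; aq. NH4Cl
Reagents that add atoms: N,N-dimethylformamide, CN(C)C=O
Why: Directed ortho-magnesiation with a hindered magnesium amide should occur at C6, which is coordinated by the ester carbonyl and acidified by the neighbouring bromine; formylation, borohydride reduction and spontaneous lactonisation with loss of benzyl alcohol then give the phthalide that stores the future formyl and diazoacetyl carbons.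

Step 10
Reactants: 16 6,7-bis(benzyloxy)-4-bromoisobenzofuran-1(3H)-one
Product: 17 6,7-bis(benzyloxy)-1-oxo-1,3-dihydroisobenzofuran-4-carbaldehyde
Conditions: Pd(OAc)2 (1 mol%), di(1-adamantyl)-n-butylphosphine (3 mol%), TMEDA, CO/H2 (1:1, 5 bar), toluene, 100 °C
Reagents that add atoms: carbon monoxide, [C-]#[O+]
Why: Palladium-catalysed reductive carbonylation (formylation) of an aryl bromide tolerates lactones and benzyl ethers and delivers the aldehyde in one step.

Step 11
Reactants: 17 6,7-bis(benzyloxy)-1-oxo-1,3-dihydroisobenzofuran-4-carbaldehyde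
Product: 18 rac-6,7-bis(benzyloxy)-4-(1-hydroxyprop-2-en-1-yl)isobenzofuran-1(3H)-one
Conditions: CH2=CHMgBr (1.05 equiv), THF, −78 °C; aq. NH4Cl
Reagents that add atoms: vinylmagnesium bromide, C=C[Mg]Br
Why: Grignard 1,2-addition to the aldehyde is far faster than attack on the lactone at −78 °C with one equivalent of reagent.

Step 12
Reactants: 18 rac-6,7-bis(benzyloxy)-4-(1-hydroxyprop-2-en-1-yl)isobenzofuran-1(3H)-one
Product: 19 6,7-bis(benzyloxy)-4-{(S)-hydroxy[(R)-oxiran-2-yl]methyl}isobenzofuran-1(3H)-one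
Conditions: Ti(OiPr)4 (0.2 equiv), L-(+)-diisopropyl tartrate (0.24 equiv), t-BuOOH (0.55 equiv), 4 Å MS, CH2Cl2, −20 °C
Reagents that add atoms: tert-butyl hydroperoxide, CC(C)(C)OO
Why: The same Sharpless kinetic resolution as in step 2 (aryl in place of alkynyl, same priority pattern) should epoxidise the (R)-alcohol selectively to the erythro (S,R) epoxy alcohol and so set both stereocentres of the second flavanyl unit.

Step 13
Reactants: 19 6,7-bis(benzyloxy)-4-{(S)-hydroxy[(R)-oxiran-2-yl]methyl}isobenzofuran-1(3H)-one; 5 3,5-bis(benzyloxy)phenol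
Product: 20 6,7-bis(benzyloxy)-4-{(R)-[3,5-bis(benzyloxy)phenoxy][(R)-oxiran-2-yl]methyl}isobenzofuran-1(3H)-one
Conditions: PPh3, DIAD, toluene, 0 °C → rt
Reagents that add atoms: none
Why: Mitsunobu etherification with inversion (S → R) at the benzylic carbinol, whose ionisation is disfavoured by the adjacent epoxide and the lactone-bearing ring, gives the threo ether required for the cis chroman.

Step 14
Reactants: 20 6,7-bis(benzyloxy)-4-{(R)-[3,5-bis(benzyloxy)phenoxy][(R)-oxiran-2-yl]methyl}isobenzofuran-1(3H)-one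
Product: 21 1-[2,3-bis(benzyloxy)-5-{(R)-[3,5-bis(benzyloxy)phenoxy][(R)-oxiran-2-yl]methyl}-6-(hydroxymethyl)phenyl]ethan-1-one
Conditions: MeLi (1.1 equiv), THF, −78 °C; aq. NH4Cl at −78 °C
Reagents that add atoms: methyllithium, [Li]C
Why: Single addition of an organolithium to a phthalide stops at the lithium hemiketal, which is stable at −78 °C, so the lactone is unfolded into the methyl ketone (future diazoacetyl group) and the benzylic alcohol (future formyl group) while the epoxide is untouched in the absence of a Lewis acid.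

Step 15
Reactants: 21 1-[2,3-bis(benzyloxy)-5-{(R)-[3,5-bis(benzyloxy)phenoxy][(R)-oxiran-2-yl]methyl}-6-(hydroxymethyl)phenyl]ethan-1-one
Product: 22 1-[2,3-bis(benzyloxy)-5-{(R)-[3,5-bis(benzyloxy)phenoxy][(R)-oxiran-2-yl]methyl}-6-{[(tert-butyldimethylsilyl)oxy]methyl}phenyl]ethan-1-one
Conditions: TBSCl, imidazole, DMF, 0 °C → rt
Reagents that add atoms: tert-butyldimethylsilyl chloride, CC(C)(C)[Si](C)(C)Cl
Why: Silylation takes place at the only primary hydroxyl, the tertiary hemiketal hydroxyl being unreactive, so ring–chain equilibration funnels the material into the open-chain silyl ether, and no other hydroxyl is present at this stage.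

Step 16
Reactants: 22 1-[2,3-bis(benzyloxy)-5-{(R)-[3,5-bis(benzyloxy)phenoxy][(R)-oxiran-2-yl]methyl}-6-{[(tert-butyldimethylsilyl)oxy]methyl}phenyl]ethan-1-one
Product: 23 1-[2,3-bis(benzyloxy)-5-[(2R,3R)-5,7-bis(benzyloxy)-3-hydroxychroman-2-yl]-6-{[(tert-butyldimethylsilyl)oxy]methyl}phenyl]ethan-1-one
Conditions: AuCl3 (5 mol%), AgOTf (15 mol%), CH2Cl2, 0 °C → rt
Reagents that add atoms: none
Why: Gold-catalysed intramolecular Friedel–Crafts epoxide–arene cycloalkylation (6-endo attack of the phloroglucinol ring on the primary epoxide carbon) closes the pyran ring without touching the stereocentres and is mild enough not to ionise the benzylic ether, so the (2R,3R) cis chromanol should result; the shielded silyl ether oxygen would have to attack the internal, inductively deactivated epoxide carbon.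

Step 17
Reactants: 23 1-[2,3-bis(benzyloxy)-5-[(2R,3R)-5,7-bis(benzyloxy)-3-hydroxychroman-2-yl]-6-{[(tert-butyldimethylsilyl)oxy]methyl}phenyl]ethan-1-one; 9 3,4,5-tris(benzyloxy)benzoic acid
Product: 24 (2R,3R)-2-[3-acetyl-4,5-bis(benzyloxy)-2-{[(tert-butyldimethylsilyl)oxy]methyl}phenyl]-5,7-bis(benzyloxy)chroman-3-yl 3,4,5-tris(benzyloxy)benzoate
Conditions: EDC·HCl, DMAP, CH2Cl2, rt
Reagents that add atoms: none
Why: Steglich esterification of the only free hydroxyl, with retention at C3; the ketone and silyl ether are inert.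

Step 18
Reactants: 24 (2R,3R)-2-[3-acetyl-4,5-bis(benzyloxy)-2-{[(tert-butyldimethylsilyl)oxy]methyl}phenyl]-5,7-bis(benzyloxy)chroman-3-yl 3,4,5-tris(benzyloxy)benzoate
Product: 26 (2R,3R)-5,7-bis(benzyloxy)-2-[4,5-bis(benzyloxy)-2-{[(tert-butyldimethylsilyl)oxy]methyl}-3-(diazoacetyl)phenyl]chroman-3-yl 3,4,5-tris(benzyloxy)benzoate, via trifluoroacetyl ketone 25 (not isolated)
Conditions: LiN(SiMe3)2 (1.1 equiv), THF, −78 °C; CF3CO2CH2CF3; then MsN3, Et3N, H2O (1 equiv), MeCN, rt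
Reagents that add atoms: methanesulfonyl azide, CS(=O)(=O)N=[N+]=[N-]
Why: Regitz-type detrifluoroacetylative diazo transfer: the kinetic methyl enolate is C-trifluoroacetylated, the activated diketone accepts the diazo group from the sulfonyl azide and the trifluoroacetyl group is split off; the non-nucleophilic base spares the gallate ester, which has no α-hydrogen, and no aldehyde is present yet.

Step 19
Reactants: 26 (2R,3R)-5,7-bis(benzyloxy)-2-[4,5-bis(benzyloxy)-2-{[(tert-butyldimethylsilyl)oxy]methyl}-3-(diazoacetyl)phenyl]chroman-3-yl 3,4,5-tris(benzyloxy)benzoate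
Product: 27 (2R,3R)-5,7-bis(benzyloxy)-2-[4,5-bis(benzyloxy)-3-(diazoacetyl)-2-(hydroxymethyl)phenyl]chroman-3-yl 3,4,5-tris(benzyloxy)benzoate
Conditions: Bu4NF, AcOH (1:1), THF, 0 °C → rt
Reagents that add atoms: none
Why: Buffered fluoride cleaves the primary silyl ether without acid, which a diazo ketone would not survive, and without free alkoxide, which could attack the gallate.

Step 20
Reactants: 27 (2R,3R)-5,7-bis(benzyloxy)-2-[4,5-bis(benzyloxy)-3-(diazoacetyl)-2-(hydroxymethyl)phenyl]chroman-3-yl 3,4,5-tris(benzyloxy)benzoate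
Product: 28 (2R,3R)-5,7-bis(benzyloxy)-2-[4,5-bis(benzyloxy)-3-(diazoacetyl)-2-formylphenyl]chroman-3-yl 3,4,5-tris(benzyloxy)benzoate
Conditions: activated MnO2 (excess), CH2Cl2, rt; filtered and used at once
Reagents that add atoms: none
Why: Heterogeneous MnO2 oxidation is specific for the benzylic alcohol, stops at the aldehyde and is neutral, and diazo compounds tolerate this oxidant; the aldehyde is unveiled only now because a 2-formylbenzoic acid would react as its cyclic pseudo-acid and a free aldehyde would not survive the enolate chemistry of step 18.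

Step 21
Reactants: 10 (2R,3R)-5,7-bis(benzyloxy)-2-ethynylchroman-3-yl 3,4,5-tris(benzyloxy)benzoate; 28 (2R,3R)-5,7-bis(benzyloxy)-2-[4,5-bis(benzyloxy)-3-(diazoacetyl)-2-formylphenyl]chroman-3-yl 3,4,5-tris(benzyloxy)benzoate
Product: 31 3,4-bis(benzyloxy)-6-hydroxy-1,7-bis[(2R,3R)-5,7-bis(benzyloxy)-3-{[3,4,5-tris(benzyloxy)benzoyl]oxy}chroman-2-yl]-5H-benzo[7]annulen-5-one, via 2-benzopyrylium-4-olate 29 (not isolated), via oxygen-bridged cycloadduct 30 (not isolated)
Conditions: Rh2(OAc)4 (2 mol%), 10 (1.5 equiv), CH2Cl2, 40 °C, slow addition of 28; then BF3·OEt2, 0 °C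
Reagents that add atoms: none
Why: Rh2(OAc)4 (divalent rhodium) converts the diazo ketone into a carbenoid at the future C6, which is captured by the oxygen of the ortho formyl group in a six-membered closure to give the aromatic 2-benzopyrylium-4-olate 29; this carbonyl ylide adds as a 1,3-dipole across the alkyne of 10 in a concerted suprafacial cycloaddition that forms C6–C7 and C8–C9 and closes the seven-membered carbocycle as the oxygen-bridged adduct 30, the closest known reaction type being the tandem carbonyl-ylide formation–cycloaddition of diazo ketones with alkynes. BF3·OEt2 then ionises the benzylic and allylic C9–O bond (cation stabilised by the para benzyloxy group and the C7=C8 bond), and loss of the C6 proton gives the aromatic tropolone with the former bridge oxygen as the C6 hydroxyl, as known for 8-oxabicyclo[3.2.1]octadienones. The two bridgehead centres of 30 arise without control and are erased on aromatisation, so no lasting stereocentre is formed and the four flavanyl centres are untouched. The step needs regioselectivity (flavanyl-bearing alkyne carbon to C6, CH terminus to C9) and chemoselectivity (capture of the carbenoid by the formyl oxygen and not by the flanking benzyloxy oxygen; trapping by 10 and not ylide dimerisation). The former rests on the polarisation of the benzo-fused ylide, in which C9 is a benzylic oxocarbenium carbon and C6 an enolate carbon so that the terminal CH of a non-activated alkyne bonds to C9, reinforced by the peri flavanyl group at C1, which hinders approach of the substituted alkyne carbon to C9; the latter rests on the aromaticity gained in the six-membered carbonyl capture and on slow addition of 28 to an excess of 10.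

Step 22
Reactants: 31 3,4-bis(benzyloxy)-6-hydroxy-1,7-bis[(2R,3R)-5,7-bis(benzyloxy)-3-{[3,4,5-tris(benzyloxy)benzoyl]oxy}chroman-2-yl]-5H-benzo[7]annulen-5-one
Product: 32 3,4,6-trihydroxy-1,7-bis[(2R,3R)-5,7-dihydroxy-3-(3,4,5-trihydroxybenzoyloxy)chroman-2-yl]-5H-benzo[7]annulen-5-one (CNP0283148.1)
Conditions: H2 (1 atm), Pd(OH)2/C, THF/MeOH (1:1), rt, short contact; filtration under argon
Reagents that add atoms: none
Why: Hydrogenolysis of aryl benzyl ethers over Pd(OH)2/C is the standard last step for galloylated flavanols and, under mild conditions, should leave the gallate esters, the chroman C2–O bonds and the tropolone ring intact, giving the target with all four stereocentres unchanged.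

**Compound list**

1 | (triisopropylsilyl)acetylene | C#C[Si](C(C)C)(C(C)C)C(C)C | starting material
2 | acrolein | C=CC=O | starting material
3 | rac-5-(triisopropylsilyl)pent-1-en-4-yn-3-ol | C=CC(O)C#C[Si](C(C)C)(C(C)C)C(C)C | intermediate
4 | (S)-1-[(R)-oxiran-2-yl]-3-(triisopropylsilyl)prop-2-yn-1-ol | O[C@@H](C#C[Si](C(C)C)(C(C)C)C(C)C)[C@H]1CO1 | intermediate
5 | 3,5-bis(benzyloxy)phenol | Oc1cc(OCc2ccccc2)cc(OCc2ccccc2)c1 | starting material
6 | (R)-2-{(R)-1-[3,5-bis(benzyloxy)phenoxy]-3-(triisopropylsilyl)prop-2-yn-1-yl}oxirane | c1ccccc1COc1cc(OCc2ccccc2)cc(O[C@H](C#C[Si](C(C)C)(C(C)C)C(C)C)[C@H]2CO2)c1 | intermediate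
7 | (2R,3R)-5,7-bis(benzyloxy)-2-[(triisopropylsilyl)ethynyl]chroman-3-ol | O[C@@H]1Cc2c(OCc3ccccc3)cc(OCc3ccccc3)cc2O[C@@H]1C#C[Si](C(C)C)(C(C)C)C(C)C | intermediate
8 | (2R,3R)-5,7-bis(benzyloxy)-2-ethynylchroman-3-ol | O[C@@H]1Cc2c(OCc3ccccc3)cc(OCc3ccccc3)cc2O[C@@H]1C#C | intermediate
9 | 3,4,5-tris(benzyloxy)benzoic acid | OC(=O)c1cc(OCc2ccccc2)c(OCc2ccccc2)c(OCc2ccccc2)c1 | starting material
10 | (2R,3R)-5,7-bis(benzyloxy)-2-ethynylchroman-3-yl 3,4,5-tris(benzyloxy)benzoate | O=C(O[C@@H]1Cc2c(OCc3ccccc3)cc(OCc3ccccc3)cc2O[C@@H]1C#C)c1cc(OCc2ccccc2)c(OCc2ccccc2)c(OCc2ccccc2)c1 | intermediate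
11 | 2,3-dihydroxybenzoic acid | OC(=O)c1cccc(O)c1O | starting material
12 | 5-bromo-2,3-dihydroxybenzoic acid | OC(=O)c1cc(Br)cc(O)c1O | intermediate
13 | benzyl 2,3-bis(benzyloxy)-5-bromobenzoate | O=C(OCc1ccccc1)c1cc(Br)cc(OCc2ccccc2)c1OCc1ccccc1 | intermediate
14 | benzyl 2,3-bis(benzyloxy)-5-bromo-6-formylbenzoate | O=Cc1c(Br)cc(OCc2ccccc2)c(OCc2ccccc2)c1C(=O)OCc1ccccc1 | intermediate (not isolated)
15 | benzyl 2,3-bis(benzyloxy)-5-bromo-6-(hydroxymethyl)benzoate | OCc1c(Br)cc(OCc2ccccc2)c(OCc2ccccc2)c1C(=O)OCc1ccccc1 | intermediate (not isolated)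
16 | 6,7-bis(benzyloxy)-4-bromoisobenzofuran-1(3H)-one | O=C1OCc2c(Br)cc(OCc3ccccc3)c(OCc3ccccc3)c12 | intermediate
17 | 6,7-bis(benzyloxy)-1-oxo-1,3-dihydroisobenzofuran-4-carbaldehyde | O=Cc1cc(OCc2ccccc2)c(OCc2ccccc2)c2C(=O)OCc12 | intermediate
18 | rac-6,7-bis(benzyloxy)-4-(1-hydroxyprop-2-en-1-yl)isobenzofuran-1(3H)-one | C=CC(O)c1cc(OCc2ccccc2)c(OCc2ccccc2)c2C(=O)OCc12 | intermediate
19 | 6,7-bis(benzyloxy)-4-{(S)-hydroxy[(R)-oxiran-2-yl]methyl}isobenzofuran-1(3H)-one | O[C@@H](c1cc(OCc2ccccc2)c(OCc2ccccc2)c2C(=O)OCc12)[C@H]1CO1 | intermediate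
20 | 6,7-bis(benzyloxy)-4-{(R)-[3,5-bis(benzyloxy)phenoxy][(R)-oxiran-2-yl]methyl}isobenzofuran-1(3H)-one | c1ccccc1COc1cc(OCc2ccccc2)cc(O[C@H](c2cc(OCc3ccccc3)c(OCc3ccccc3)c3C(=O)OCc23)[C@H]2CO2)c1 | intermediate
21 | 1-[2,3-bis(benzyloxy)-5-{(R)-[3,5-bis(benzyloxy)phenoxy][(R)-oxiran-2-yl]methyl}-6-(hydroxymethyl)phenyl]ethan-1-one | c1ccccc1COc1cc(OCc2ccccc2)cc(O[C@H](c2cc(OCc3ccccc3)c(OCc3ccccc3)c(C(C)=O)c2CO)[C@H]2CO2)c1 | intermediate
22 | 1-[2,3-bis(benzyloxy)-5-{(R)-[3,5-bis(benzyloxy)phenoxy][(R)-oxiran-2-yl]methyl}-6-{[(tert-butyldimethylsilyl)oxy]methyl}phenyl]ethan-1-one | c1ccccc1COc1cc(OCc2ccccc2)cc(O[C@H](c2cc(OCc3ccccc3)c(OCc3ccccc3)c(C(C)=O)c2CO[Si](C)(C)C(C)(C)C)[C@H]2CO2)c1 | intermediate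
23 | 1-[2,3-bis(benzyloxy)-5-[(2R,3R)-5,7-bis(benzyloxy)-3-hydroxychroman-2-yl]-6-{[(tert-butyldimethylsilyl)oxy]methyl}phenyl]ethan-1-one | O[C@@H]1Cc2c(OCc3ccccc3)cc(OCc3ccccc3)cc2O[C@@H]1c1cc(OCc2ccccc2)c(OCc2ccccc2)c(C(C)=O)c1CO[Si](C)(C)C(C)(C)C | intermediate
24 | (2R,3R)-2-[3-acetyl-4,5-bis(benzyloxy)-2-{[(tert-butyldimethylsilyl)oxy]methyl}phenyl]-5,7-bis(benzyloxy)chroman-3-yl 3,4,5-tris(benzyloxy)benzoate | O=C(O[C@@H]1Cc2c(OCc3ccccc3)cc(OCc3ccccc3)cc2O[C@@H]1c1cc(OCc2ccccc2)c(OCc2ccccc2)c(C(C)=O)c1CO[Si](C)(C)C(C)(C)C)c1cc(OCc2ccccc2)c(OCc2ccccc2)c(OCc2ccccc2)c1 | intermediate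
25 | (2R,3R)-5,7-bis(benzyloxy)-2-[4,5-bis(benzyloxy)-2-{[(tert-butyldimethylsilyl)oxy]methyl}-3-(4,4,4-trifluoro-3-oxobutanoyl)phenyl]chroman-3-yl 3,4,5-tris(benzyloxy)benzoate | O=C(O[C@@H]1Cc2c(OCc3ccccc3)cc(OCc3ccccc3)cc2O[C@@H]1c1cc(OCc2ccccc2)c(OCc2ccccc2)c(C(=O)CC(=O)C(F)(F)F)c1CO[Si](C)(C)C(C)(C)C)c1cc(OCc2ccccc2)c(OCc2ccccc2)c(OCc2ccccc2)c1 | intermediate (not isolated)
26 | (2R,3R)-5,7-bis(benzyloxy)-2-[4,5-bis(benzyloxy)-2-{[(tert-butyldimethylsilyl)oxy]methyl}-3-(diazoacetyl)phenyl]chroman-3-yl 3,4,5-tris(benzyloxy)benzoate | O=C(O[C@@H]1Cc2c(OCc3ccccc3)cc(OCc3ccccc3)cc2O[C@@H]1c1cc(OCc2ccccc2)c(OCc2ccccc2)c(C(=O)C=[N+]=[N-])c1CO[Si](C)(C)C(C)(C)C)c1cc(OCc2ccccc2)c(OCc2ccccc2)c(OCc2ccccc2)c1 | intermediate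
27 | (2R,3R)-5,7-bis(benzyloxy)-2-[4,5-bis(benzyloxy)-3-(diazoacetyl)-2-(hydroxymethyl)phenyl]chroman-3-yl 3,4,5-tris(benzyloxy)benzoate | O=C(O[C@@H]1Cc2c(OCc3ccccc3)cc(OCc3ccccc3)cc2O[C@@H]1c1cc(OCc2ccccc2)c(OCc2ccccc2)c(C(=O)C=[N+]=[N-])c1CO)c1cc(OCc2ccccc2)c(OCc2ccccc2)c(OCc2ccccc2)c1 | intermediate
28 | (2R,3R)-5,7-bis(benzyloxy)-2-[4,5-bis(benzyloxy)-3-(diazoacetyl)-2-formylphenyl]chroman-3-yl 3,4,5-tris(benzyloxy)benzoate | O=C(O[C@@H]1Cc2c(OCc3ccccc3)cc(OCc3ccccc3)cc2O[C@@H]1c1cc(OCc2ccccc2)c(OCc2ccccc2)c(C(=O)C=[N+]=[N-])c1C=O)c1cc(OCc2ccccc2)c(OCc2ccccc2)c(OCc2ccccc2)c1 | intermediate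
29 | 5,6-bis(benzyloxy)-8-[(2R,3R)-5,7-bis(benzyloxy)-3-{[3,4,5-tris(benzyloxy)benzoyl]oxy}chroman-2-yl]-2-benzopyrylium-4-olate (cyclic carbonyl ylide) | O=C(O[C@@H]1Cc2c(OCc3ccccc3)cc(OCc3ccccc3)cc2O[C@@H]1c1cc(OCc2ccccc2)c(OCc2ccccc2)c2C([O-])=C[O+]=Cc12)c1cc(OCc2ccccc2)c(OCc2ccccc2)c(OCc2ccccc2)c1 | intermediate (not isolated)
30 | 3,4-bis(benzyloxy)-1,7-bis[(2R,3R)-5,7-bis(benzyloxy)-3-{[3,4,5-tris(benzyloxy)benzoyl]oxy}chroman-2-yl]-6,9-dihydro-5H-6,9-epoxybenzo[7]annulen-5-one (both bridgehead epimers) | O=C(O[C@@H]1Cc2c(OCc3ccccc3)cc(OCc3ccccc3)cc2O[C@@H]1C1=CC2OC1C(=O)c1c(OCc3ccccc3)c(OCc3ccccc3)cc([C@H]3Oc4cc(OCc5ccccc5)cc(OCc5ccccc5)c4C[C@H]3OC(=O)c3cc(OCc4ccccc4)c(OCc4ccccc4)c(OCc4ccccc4)c3)c12)c1cc(OCc2ccccc2)c(OCc2ccccc2)c(OCc2ccccc2)c1 | intermediate (not isolated)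
31 | 3,4-bis(benzyloxy)-6-hydroxy-1,7-bis[(2R,3R)-5,7-bis(benzyloxy)-3-{[3,4,5-tris(benzyloxy)benzoyl]oxy}chroman-2-yl]-5H-benzo[7]annulen-5-one (dodeca-O-benzyl target) | O=C(O[C@@H]1Cc2c(OCc3ccccc3)cc(OCc3ccccc3)cc2O[C@@H]1c1ccc2c([C@H]3Oc4cc(OCc5ccccc5)cc(OCc5ccccc5)c4C[C@H]3OC(=O)c3cc(OCc4ccccc4)c(OCc4ccccc4)c(OCc4ccccc4)c3)cc(OCc3ccccc3)c(OCc3ccccc3)c2c(=O)c1O)c1cc(OCc2ccccc2)c(OCc2ccccc2)c(OCc2ccccc2)c1 | intermediate
32 | 3,4,6-trihydroxy-1,7-bis[(2R,3R)-5,7-dihydroxy-3-(3,4,5-trihydroxybenzoyloxy)chroman-2-yl]-5H-benzo[7]annulen-5-one (CNP0283148.1) | O=C(O[C@@H]1Cc2c(O)cc(O)cc2O[C@@H]1c1ccc2c([C@H]3Oc4cc(O)cc(O)c4C[C@H]3OC(=O)c3cc(O)c(O)c(O)c3)cc(O)c(O)c2c(=O)c1O)c1cc(O)c(O)c(O)c1 | target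

**Step count and risks**

Total: 22 steps (6 to alkyne 10, 14 to diazo ketone 28, 2 after convergence). Longest linear sequence: 16 steps (steps 7–22, from 2,3-dihydroxybenzoic acid).

Steps most likely to fail:

1. Step 21. The ylide may be trapped too slowly by a non-activated alkyne, so that it dimerises or adds to the formyl group of a second molecule of 28, and the alkyne may add in the reverse orientation. Fallback: the alkyne is replaced by a polarised alkyne surrogate whose orientation is fixed by an acceptor group. Setting out from 10, radical addition of thiophenol (AIBN, 80 °C, equilibrated to the E isomer) should give (2R,3R)-5,7-bis(benzyloxy)-2-[(E)-2-(phenylsulfanyl)vinyl]chroman-3-yl 3,4,5-tris(benzyloxy)benzoate F1. Oxidation with one equivalent of mCPBA at −78 °C gives the corresponding (E)-vinyl sulfoxide F2. As an electron-poor dipolarophile, F2 should accept the enolate carbon of ylide 29 (generated from 28 with Rh2(OAc)4 as before) at its flavanyl-bearing carbon and give the 8-phenylsulfinyl-7,8-dihydro cycloadduct F3. Thermal syn-elimination of benzenesulfenic acid (toluene, 110 °C; the C7 hydrogen is cis to sulfur) then gives 30, and BF3·OEt2 leads back to the route at 31.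

2. Step 20. The diazo carbon may add to the newly formed neighbouring formyl group (closure to a diazo hydroxyindanone), or the diazo group may be lost on the oxidant. Fallback: the same ylide is generated without a formyl diazo ketone. Setting out from 26, rhodium-catalysed O–H insertion of water (Rh2(OAc)4, wet CH2Cl2) should give (2R,3R)-5,7-bis(benzyloxy)-2-[4,5-bis(benzyloxy)-2-{[(tert-butyldimethylsilyl)oxy]methyl}-3-(hydroxyacetyl)phenyl]chroman-3-yl 3,4,5-tris(benzyloxy)benzoate F4. Bu4NF/AcOH gives the 2-(hydroxymethyl) diol F5. MnO2 oxidises only the benzylic alcohol, and the aldehyde is trapped by the ketol hydroxyl as the 1-hydroxy-4-oxoisochroman-8-yl lactol F6. Ac2O/Et3N/DMAP gives the lactol acetate F7. Warming F7 with Et3N in the presence of 10 eliminates acetic acid to ylide 29 (the oxidopyrylium way of making such ylides), which adds to 10 to give 30; BF3·OEt2 then returns to the route at 31.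

3. Step 9. Metalation may occur at the other activated ring position (C4, between bromine and a benzyloxy group), or the amide base may attack the benzyl ester. Fallback: the ortho C–H bond is functionalised under carboxylate direction. Setting out from 13, saponification (LiOH, THF/H2O) gives 2,3-bis(benzyloxy)-5-bromobenzoic acid F8. Pd(OAc)2-catalysed carboxylate-directed ortho C–H alkylation with CH2Br2 (K2HPO4, 140 °C) followed by lactonisation in the same flask should give 16, where the fallback rejoins the route. Palladium stays divalent or higher, so the aryl bromide is not consumed, and the carboxylate can reach only the C6–H bond.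

**Further compounds**

F1 | step 21 | (2R,3R)-5,7-bis(benzyloxy)-2-[(E)-2-(phenylsulfanyl)vinyl]chroman-3-yl 3,4,5-tris(benzyloxy)benzoate | O=C(O[C@@H]1Cc2c(OCc3ccccc3)cc(OCc3ccccc3)cc2O[C@@H]1/C=C/Sc1ccccc1)c1cc(OCc2ccccc2)c(OCc2ccccc2)c(OCc2ccccc2)c1
F2 | step 21 | (2R,3R)-5,7-bis(benzyloxy)-2-[(E)-2-(phenylsulfinyl)vinyl]chroman-3-yl 3,4,5-tris(benzyloxy)benzoate (both sulfur epimers) | O=C(O[C@@H]1Cc2c(OCc3ccccc3)cc(OCc3ccccc3)cc2O[C@@H]1/C=C/S(=O)c1ccccc1)c1cc(OCc2ccccc2)c(OCc2ccccc2)c(OCc2ccccc2)c1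
F3 | step 21 | 8-(phenylsulfinyl)-7,8-dihydro analogue of cycloadduct 30 (3,4-bis(benzyloxy)-8-(phenylsulfinyl)-1,7-bis(flavanyl gallate)-6,7,8,9-tetrahydro-5H-6,9-epoxybenzo[7]annulen-5-one) | O=C(O[C@@H]1Cc2c(OCc3ccccc3)cc(OCc3ccccc3)cc2O[C@@H]1C1C(S(=O)c2ccccc2)C2OC1C(=O)c1c(OCc3ccccc3)c(OCc3ccccc3)cc([C@H]3Oc4cc(OCc5ccccc5)cc(OCc5ccccc5)c4C[C@H]3OC(=O)c3cc(OCc4ccccc4)c(OCc4ccccc4)c(OCc4ccccc4)c3)c12)c1cc(OCc2ccccc2)c(OCc2ccccc2)c(OCc2ccccc2)c1
F4 | step 20 | (2R,3R)-5,7-bis(benzyloxy)-2-[4,5-bis(benzyloxy)-2-{[(tert-butyldimethylsilyl)oxy]methyl}-3-(hydroxyacetyl)phenyl]chroman-3-yl 3,4,5-tris(benzyloxy)benzoate | O=C(O[C@@H]1Cc2c(OCc3ccccc3)cc(OCc3ccccc3)cc2O[C@@H]1c1cc(OCc2ccccc2)c(OCc2ccccc2)c(C(=O)CO)c1CO[Si](C)(C)C(C)(C)C)c1cc(OCc2ccccc2)c(OCc2ccccc2)c(OCc2ccccc2)c1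
F5 | step 20 | (2R,3R)-5,7-bis(benzyloxy)-2-[4,5-bis(benzyloxy)-3-(hydroxyacetyl)-2-(hydroxymethyl)phenyl]chroman-3-yl 3,4,5-tris(benzyloxy)benzoate | O=C(O[C@@H]1Cc2c(OCc3ccccc3)cc(OCc3ccccc3)cc2O[C@@H]1c1cc(OCc2ccccc2)c(OCc2ccccc2)c(C(=O)CO)c1CO)c1cc(OCc2ccccc2)c(OCc2ccccc2)c(OCc2ccccc2)c1
F6 | step 20 | (2R,3R)-5,7-bis(benzyloxy)-2-[5,6-bis(benzyloxy)-1-hydroxy-4-oxoisochroman-8-yl]chroman-3-yl 3,4,5-tris(benzyloxy)benzoate | O=C(O[C@@H]1Cc2c(OCc3ccccc3)cc(OCc3ccccc3)cc2O[C@@H]1c1cc(OCc2ccccc2)c(OCc2ccccc2)c2C(=O)COC(O)c12)c1cc(OCc2ccccc2)c(OCc2ccccc2)c(OCc2ccccc2)c1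
F7 | step 20 | (2R,3R)-2-[1-acetoxy-5,6-bis(benzyloxy)-4-oxoisochroman-8-yl]-5,7-bis(benzyloxy)chroman-3-yl 3,4,5-tris(benzyloxy)benzoate | O=C(O[C@@H]1Cc2c(OCc3ccccc3)cc(OCc3ccccc3)cc2O[C@@H]1c1cc(OCc2ccccc2)c(OCc2ccccc2)c2C(=O)COC(OC(C)=O)c12)c1cc(OCc2ccccc2)c(OCc2ccccc2)c(OCc2ccccc2)c1
F8 | step 9 | 2,3-bis(benzyloxy)-5-bromobenzoic acid | OC(=O)c1cc(Br)cc(OCc2ccccc2)c1OCc1ccccc1
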